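**Retrosynthetic overview**
1. Target 10 comes from acetyl chromene 7 and benzoyl chloride; the 1,3-diketone C–C bond is made last by enolate C-acylation.
2. 7 comes from aryl isopropenyl ether 3 and ethyl vinyl ether by a polar [4+2] annulation that joins C2 to C3 and C4 to C4a of the pyran ring (ring B) in one flask. The two-carbon unit enters as a vinyl ether and reaches the C3=C4 alkene by loss of ethanol.
3. Enabling feature: C2 is a gem-dimethyl carbon on the aryl oxygen O1, so it can be a tertiary aryl oxocarbenium ion. C4a of ring A is ortho to O1 and ortho to the chelated 5-OH, so C2=O1(+)–C8a=C4a is a cationic 2-oxa-diene.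
4. 3 comes from 1-(2,4-dihydroxy-6-methoxyphenyl)ethanone 1 and 2-bromopropene by O-vinylation of the unchelated 4-OH.
5. Ring order: ring A (benzene) is bought; ring B (2H-pyran) is the only ring formed, in step 2.

Key step: step 2

Assumption: 1 is taken as a catalogue compound, and the target, drawn as the diketo form, is the same compound as its chelated keto-enol tautomer; it has no stereocentre.

**Step 1**
Reactants: 1 1-(2,4-dihydroxy-6-methoxyphenyl)ethanone; 2 2-bromopropene
Product: 3 1-[2-hydroxy-6-methoxy-4-(prop-1-en-2-yloxy)phenyl]ethanone
Conditions: CuI (10 mol%), N,N-dimethylglycine hydrochloride (30 mol%), Cs2CO3 (1.6 equiv), 2 (3 equiv), 1,4-dioxane, 80 °C, sealed tube; chromatography on Et3N-washed silica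
Reagents that add atoms: 2-bromopropene, CC(Br)=C
Why: Ullmann-type copper-catalysed C–O coupling of a phenol with a vinyl bromide, in which the more acidic, unchelated 4-OH should couple while the 2-OH stays locked in its hydrogen bond to the acetyl group.

**Step 2**
Reactants: 3 1-[2-hydroxy-6-methoxy-4-(prop-1-en-2-yloxy)phenyl]ethanone; 4 ethyl vinyl ether
Product: 7 1-(5-hydroxy-7-methoxy-2,2-dimethyl-2H-chromen-6-yl)ethanone, via alpha-chloro ether 5 (not isolated), via 4-ethoxychroman 6 (not isolated)
Conditions: HCl (1.05 equiv, 1 M in Et2O), CH2Cl2, −78 °C; then 2,6-di-tert-butyl-4-methylpyridine (1.3 equiv), ZnCl2 (1.5 equiv, 1 M in Et2O), ethyl vinyl ether (1.2 equiv, added over 1 h), −78 to −30 °C; then camphorsulfonic acid (0.5 equiv), 40 °C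
Reagents that add atoms: ethyl vinyl ether, C=COCC
Why: Proposed new method: HCl adds across the isopropenyl ether of 3 to give the tertiary alpha-chloro ether 5, which ZnCl2 ionises to the aryl oxocarbenium ion C2=O1(+)–C8a=C4a; chloride is its only possible leaving group, so the aryl–oxygen bond stays intact. The terminal CH2 of ethyl vinyl ether attacks C2 (first new bond, C2–C3), and the ethoxycarbenium ion formed at C4 is trapped by C4a in a 6-exo-trig Friedel–Crafts closure of the pyran ring (second new bond, C4–C4a), a stepwise polar [4+2] annulation; acid-induced loss of ethanol from 6 through the benzylic cation, stabilised by three ring oxygens, then sets the C3=C4 double bond. The closest known reaction types are the oxa-Povarov reaction of aldehyde-derived aryl oxocarbenium ions with alkenes, the Povarov reaction of N-aryl iminium ions with vinyl ethers and the acid-catalysed dimerisation of aryl vinyl ethers to 4-aryloxychromans; new here are the ketone-level gem-dimethyl oxocarbenium ion, the vinyl ether as acetylene equivalent and the acyl-bearing ring. The only stereocentre formed (C4 of 6, racemic) is destroyed in the elimination, so no stereocontrol is needed. The step needs ring closure at the carbon between the 2-OH and the ether oxygen and not at the carbon next to OMe: the O–H···O=C chelate makes the hydroxyl the dominant ortho director and fixes the ring bond between these two carbons as the more olefinic one, the same preference that halogenation and Claisen rearrangement show in 2-hydroxy-4,6-dialkoxyacetophenones. It also needs cyclisation to outrun oligomerisation of the vinyl ether, which the intramolecular six-ring closure (gem-dimethyl effect), the slow near-stoichiometric addition and the proton trap should secure.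

**Step 3**
Reactants: 7 1-(5-hydroxy-7-methoxy-2,2-dimethyl-2H-chromen-6-yl)ethanone; 8 benzoyl chloride
Product: 10 1-(5-hydroxy-7-methoxy-2,2-dimethyl-2H-chromen-6-yl)-3-phenylpropane-1,3-dione, via dilithium phenoxide-enolate 9 (not isolated)
Conditions: LiN(SiMe3)2 (3.3 equiv), THF, −78 to −10 °C; then benzoyl chloride (1.05 equiv), −78 °C to rt; cold aq NH4Cl
Reagents that add atoms: benzoyl chloride, O=C(Cl)c1ccccc1
Why: Claisen-type C-acylation (the direct form of the Baker–Venkataraman transformation), in which the enolate carbon of dianion 9 is benzoylated and the extra equivalent of base deprotonates the more acidic diketone, which should prevent a second acylation.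

**Compound list**
1 | 1-(2,4-dihydroxy-6-methoxyphenyl)ethanone | CC(=O)c1c(O)cc(O)cc1OC | starting material
2 | 2-bromopropene | CC(Br)=C | starting material
3 | 1-[2-hydroxy-6-methoxy-4-(prop-1-en-2-yloxy)phenyl]ethanone | CC(=O)c1c(O)cc(OC(C)=C)cc1OC | intermediate
4 | ethyl vinyl ether | C=COCC | starting material
5 | 1-[4-(2-chloropropan-2-yloxy)-2-hydroxy-6-methoxyphenyl]ethanone | CC(=O)c1c(O)cc(OC(C)(C)Cl)cc1OC | intermediate
6 | 1-(4-ethoxy-5-hydroxy-7-methoxy-2,2-dimethyl-3,4-dihydro-2H-chromen-6-yl)ethanone (racemic) | CCOC1CC(C)(C)Oc2cc(OC)c(C(C)=O)c(O)c12 | intermediate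
7 | 1-(5-hydroxy-7-methoxy-2,2-dimethyl-2H-chromen-6-yl)ethanone | CC(=O)c1c(OC)cc2OC(C)(C)C=Cc2c1O | intermediate
8 | benzoyl chloride | O=C(Cl)c1ccccc1 | starting material
9 | dilithium phenoxide-enolate of 7 | [Li+].[Li+].C=C([O-])c1c(OC)cc2OC(C)(C)C=Cc2c1[O-] | intermediate
10 | 1-(5-hydroxy-7-methoxy-2,2-dimethyl-2H-chromen-6-yl)-3-phenylpropane-1,3-dione | COc1cc2c(c(O)c1C(=O)CC(=O)c1ccccc1)C=CC(C)(C)O2 | target

**Totals**
Total step count: 3. Longest linear sequence: 3 steps (1 to 3 to 7 to 10).

**Steps most likely to fail**

1. Step 2 (proposed method). The vinyl ether may oligomerise faster than the ring closes, the oxocarbenium ion may revert to the enol ether, or closure may occur at the ortho carbon next to the methoxy group. Fallback with known chemistry, setting out from 1 and coming back at 7: the 4-OH of 1 would be alkylated with 3-chloro-3-methylbut-1-yne (K2CO3, KI, acetone, reflux) to give 1-[2-hydroxy-6-methoxy-4-(2-methylbut-3-yn-2-yloxy)phenyl]ethanone F1. Heating F1 in N,N-diethylaniline at about 180 °C should then give 7 by aromatic propargyl Claisen rearrangement, 1,5-hydrogen shift and oxa-6π electrocyclisation, directed to the carbon next to the chelated hydroxyl.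

2. Step 1. The chelating ortho-hydroxy ketone may sequester the copper catalyst, both hydroxyls may be vinylated, or the volatile bromide may be lost. Fallback, setting out from 1 and coming back at 3: Mitsunobu etherification of the unchelated 4-OH with 1-chloropropan-2-ol (PPh3, diisopropyl azodicarboxylate, THF, 0 °C to rt) would give racemic 1-[4-(1-chloropropan-2-yloxy)-2-hydroxy-6-methoxyphenyl]ethanone F2. E2 elimination of HCl with KOC(CH3)3 (3 equiv) in DMSO at rt should then give 3, since the only hydrogen beta to chlorine is the one on the oxygen-bearing carbon.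

3. Step 3. O-acylation or double acylation may compete with C-acylation, and the product may cyclodehydrate to the flavone if the work-up is too acidic. Fallback, setting out from 7 and coming back at 10: the hindered phenol would be esterified with benzoyl chloride in pyridine (DMAP, 60 °C) to give 6-acetyl-7-methoxy-2,2-dimethyl-2H-chromen-5-yl benzoate F3. Baker–Venkataraman rearrangement of isolated F3 (powdered KOH, pyridine, 50 °C, then cold dilute acetic acid) should deliver 10 by intramolecular acyl transfer from oxygen to the enolate carbon.

**Further compounds**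
F1 | step 2 | 1-[2-hydroxy-6-methoxy-4-(2-methylbut-3-yn-2-yloxy)phenyl]ethanone | CC(=O)c1c(O)cc(OC(C)(C)C#C)cc1OC
F2 | step 1 | 1-[4-(1-chloropropan-2-yloxy)-2-hydroxy-6-methoxyphenyl]ethanone (racemic) | CC(=O)c1c(O)cc(OC(C)CCl)cc1OC
F3 | step 3 | 6-acetyl-7-methoxy-2,2-dimethyl-2H-chromen-5-yl benzoate | CC(=O)c1c(OC)cc2OC(C)(C)C=Cc2c1OC(=O)c1ccccc1
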